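The α-methylene-γ-butyrolactone is disconnected across O–C6 and C11–C7 (germacrane numbering). C6 is allylic to the C4=C5 alkene of the ten-membered ring and C7 is its neighbour, so both bonds are the retron of a palladium-catalysed diene heteroannulation: 2-bromoacrylic acid adds across the C6=C7 terminus of an acyclic (4E,6E)-diene, the vinylpalladium bonding C11 to C7 and the carboxylate closing on the C4–C6 π-allyl at C6. One operation thus installs the whole trans-lactone and leaves the 4E alkene. The diene precursor, two enal-derived homopropargylic alcohols joined by Suzuki coupling, already carries C2 and C9; ring-closing metathesis then forms the carbocycle with its 1(10)Z alkene.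

Key step: step 8

Assumption: positions are given in germacrane numbering of the target (C1=C10, C4=C5, lactone O on C6, C7–C11, C11=C13, ester on C9), and the sense of induction of the chiral catalysts in steps 1 and 4 is assigned by analogy, the mirror-image catalyst being used if a step gave the opposite sense; in step 8 the ligand enantiomer is chosen to deliver 13.

Step 1
Reactants: 1 (E)-but-2-enal; 2 allenylboronic acid pinacol ester
Product: 3 (4R,5E)-hept-5-en-1-yn-4-ol
Conditions: (R)-TRIP (3,3′-bis(2,4,6-triisopropylphenyl)-BINOL hydrogen phosphate, 5 mol %), 4 Å MS, toluene, −20 °C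
Reagents that add atoms: none
Why: Chiral-phosphoric-acid-catalysed propargylboration, in which the allenylboronate adds SE2′ through a closed six-membered transition state to the carbonyl group only and the catalyst, hydrogen-bonded to the boronate oxygen and the formyl hydrogen, selects the aldehyde face and so sets C2 as R.

Step 2
Reactants: 3 (4R,5E)-hept-5-en-1-yn-4-ol
Product: 4 tert-butyl[(4R,5E)-hept-5-en-1-yn-4-yloxy]dimethylsilane
Conditions: TBSCl, imidazole, DMF, rt
Reagents that add atoms: TBSCl, CC(C)(C)[Si](C)(C)Cl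
Why: Standard silylation of a secondary alcohol that does not touch the stereocentre.

Step 3
Reactants: 4 tert-butyl[(4R,5E)-hept-5-en-1-yn-4-yloxy]dimethylsilane
Product: 6 tert-butyl{[(1E,4R,5E)-1-iodo-2-methylhepta-1,5-dien-4-yl]oxy}dimethylsilane, via alkenyldimethylalane 5 (not isolated)
Conditions: AlMe3 (2.5 equiv), Cp2ZrCl2 (0.3 equiv), H2O (1 equiv), CH2Cl2, −25 °C; then I2, THF, −25 to 0 °C
Reagents that add atoms: AlMe3, C[Al](C)C; iodine, II
Why: Negishi zirconium-catalysed carboalumination adds Me–Al syn across the terminal alkyne (methyl to the internal carbon, the internal alkene being inert) and iodinolysis with retention gives the E iodide that carries the future 4E geometry.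

Step 4
Reactants: 7 2-methylprop-2-enal (methacrolein); 2 allenylboronic acid pinacol ester
Product: 8 (3S)-2-methylhex-1-en-5-yn-3-ol
Conditions: (S)-TRIP (5 mol %), 4 Å MS, toluene, −20 °C
Reagents that add atoms: none
Why: The same chiral-phosphoric-acid-catalysed propargylboration with the mirror-image catalyst attacks the other aldehyde face and sets C9 as S.

Step 5
Reactants: 8 (3S)-2-methylhex-1-en-5-yn-3-ol
Product: 9 triethyl{[(3S)-2-methylhex-1-en-5-yn-3-yl]oxy}silane
Conditions: TESCl, imidazole, CH2Cl2, 0 °C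
Reagents that add atoms: TESCl, CC[Si](CC)(CC)Cl
Why: Silylation gives an ether that survives the coming basic steps yet can later be removed in the presence of the tert-butyldimethylsilyl ether.

Step 6
Reactants: 9 triethyl{[(3S)-2-methylhex-1-en-5-yn-3-yl]oxy}silane
Product: 10 2-[(1E,4S)-5-methyl-4-(triethylsilyloxy)hexa-1,5-dien-1-yl]-4,4,5,5-tetramethyl-1,3,2-dioxaborolane
Conditions: pinacolborane (1.3 equiv), Cp2Zr(H)Cl (10 mol %), Et3N (10 mol %), neat, 60 °C
Reagents that add atoms: pinacolborane, [H]B1OC(C)(C)C(C)(C)O1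
Why: Zirconium-hydride-catalysed hydroboration adds H–B syn and anti-Markovnikov to the terminal alkyne to give the E alkenylboronate, the hindered 1,1-disubstituted alkene reacting far more slowly.

Step 7
Reactants: 6 tert-butyl{[(1E,4R,5E)-1-iodo-2-methylhepta-1,5-dien-4-yl]oxy}dimethylsilane; 10 2-[(1E,4S)-5-methyl-4-(triethylsilyloxy)hexa-1,5-dien-1-yl]-4,4,5,5-tetramethyl-1,3,2-dioxaborolane
Product: 11 (3S,5E,7E,10R,11E)-10-(tert-butyldimethylsilyloxy)-2,8-dimethyl-3-(triethylsilyloxy)trideca-1,5,7,11-tetraene
Conditions: Pd(PPh3)4 (5 mol %), aq. K3PO4 (3 equiv), THF, 50 °C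
Reagents that add atoms: none
Why: Suzuki–Miyaura coupling of an alkenyl iodide with an alkenylboronate proceeds with retention at both partners and so gives the (4E,6E)-diene (germacrane C4–C7), the silyl ethers tolerating the mild aqueous base.

Step 8
Reactants: 11 (3S,5E,7E,10R,11E)-10-(tert-butyldimethylsilyloxy)-2,8-dimethyl-3-(triethylsilyloxy)trideca-1,5,7,11-tetraene; 12 2-bromoprop-2-enoic acid (2-bromoacrylic acid)
Product: 13 (4S,5R)-5-[(1E,4R,5E)-4-(tert-butyldimethylsilyloxy)-2-methylhepta-1,5-dien-1-yl]-3-methylidene-4-[(2S)-3-methyl-2-(triethylsilyloxy)but-3-en-1-yl]oxolan-2-one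
Conditions: Pd2(dba)3 (5 mol %), MonoPhos (12 mol %, the enantiomer that sets C7 as S), K2CO3 (2.5 equiv), DMF, 60 °C, 12 (1.5 equiv) added over 4 h
Reagents that add atoms: none
Why: Zerovalent palladium inserts into the C–Br bond of potassium 2-bromoacrylate, the alkenylpalladium adds syn across the disubstituted C6=C7 end of the diene so that C11 bonds to C7 and palladium sits on C6 as an η3-allyl over C4–C6, and the tethered carboxylate then forms the O–C6 bond with release of zerovalent palladium. The closest known reaction type is the Larock heteroannulation of 1,3-dienes by organic halides that carry a carboxylic acid or another O–H or N–H nucleophile. The lactone ring closes by 5-exo capture of the allyl terminus C6, since capture at C4 would need a seven-membered ring at a fully substituted carbon. C7 is set in the carbopalladation, where the two faces of the acyclic alkene are told apart by the chiral phosphoramidite on palladium because the resident centres C2 and C9 are remote. C6 is set trans to C7 by syn C–O reductive elimination within the six-membered oxapalladacycle on the E alkene and, because the product is an allylic ester that zerovalent palladium can re-ionise, by equilibration to the more stable trans-4,5-disubstituted lactone, while the 4E geometry survives because syn–anti exchange would need a σ-palladium at the tertiary C4. The step needs site selectivity for the conjugated diene over the propenyl and isopropenyl groups and for C7 over C4, which π-allyl stabilisation of diene insertion, the 1,2- and 1,1-disubstitution of the isolated alkenes next to silyloxy-bearing carbons and the full substitution of C4 should secure.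

Step 9
Reactants: 13 (4S,5R)-5-[(1E,4R,5E)-4-(tert-butyldimethylsilyloxy)-2-methylhepta-1,5-dien-1-yl]-3-methylidene-4-[(2S)-3-methyl-2-(triethylsilyloxy)but-3-en-1-yl]oxolan-2-one
Product: 14 (4S,5R)-5-[(1E,4R,5E)-4-(tert-butyldimethylsilyloxy)-2-methylhepta-1,5-dien-1-yl]-4-[(2S)-2-hydroxy-3-methylbut-3-en-1-yl]-3-methylideneoxolan-2-one
Conditions: PPTS (0.2 equiv), MeOH/CH2Cl2 1:1, 0 °C
Reagents that add atoms: none
Why: Acid-catalysed methanolysis cleaves the secondary triethylsilyl ether much faster than the secondary tert-butyldimethylsilyl ether, and the lactone is stable to weakly acidic methanol.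

Step 10
Reactants: 14 (4S,5R)-5-[(1E,4R,5E)-4-(tert-butyldimethylsilyloxy)-2-methylhepta-1,5-dien-1-yl]-4-[(2S)-2-hydroxy-3-methylbut-3-en-1-yl]-3-methylideneoxolan-2-one
Product: 15 (1(10)Z,2R,4E,6R,7S,9S)-2-(tert-butyldimethylsilyloxy)-9-hydroxygermacra-1(10),4,11(13)-trien-12,6-olide
Conditions: second-generation Hoveyda–Grubbs catalyst (15 mol % in two portions), toluene (1 mM), 90 °C, argon sparge
Reagents that add atoms: none
Why: Ring-closing metathesis in which the catalyst loads at the propenyl group, closes onto the isopropenyl group with help from the free allylic hydroxyl and expels propene, the cis (Z) geometry of the new trisubstituted alkene being the one normally delivered on closure of a ten-membered ring and the stereocentres staying untouched.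

Step 11
Reactants: 16 methyl but-2-ynoate
Product: 18 methyl (2Z)-2-(hydroxymethyl)but-2-enoate, via α-aluminoenoate 17 (not isolated)
Conditions: i-Bu2AlH (1.1 equiv), N-methylmorpholine N-oxide (1.1 equiv), THF, 0 °C; then CH2O gas (from cracked paraformaldehyde), −78 °C to rt
Reagents that add atoms: formaldehyde, C=O
Why: Syn hydroalumination of the ynoate puts hydrogen on C3 and aluminium on C2, and hydroxymethylation of the α-aluminoenoate with retention gives the Z (angelate-type) geometry, a vinylalumination route to a Morita–Baylis–Hillman-type product.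

Step 12
Reactants: 18 methyl (2Z)-2-(hydroxymethyl)but-2-enoate
Product: 19 methyl (2Z)-2-[(tert-butyldimethylsilyloxy)methyl]but-2-enoate
Conditions: TBSCl, imidazole, CH2Cl2, 0 °C to rt
Reagents that add atoms: TBSCl, CC(C)(C)[Si](C)(C)Cl
Why: Silylation of the primary allylic alcohol prevents self-acylation in the later esterification.

Step 13
Reactants: 19 methyl (2Z)-2-[(tert-butyldimethylsilyloxy)methyl]but-2-enoate
Product: 20 (2Z)-2-[(tert-butyldimethylsilyloxy)methyl]but-2-enoic acid
Conditions: LiOH·H2O, THF/H2O 3:1, 0 °C to rt; then 1 M HCl to pH 4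
Reagents that add atoms: lithium hydroxide, [Li+].[OH-]
Why: Saponification of the methyl ester at low temperature should leave the primary silyl ether and the Z trisubstituted alkene intact.

Step 14
Reactants: 15 (1(10)Z,2R,4E,6R,7S,9S)-2-(tert-butyldimethylsilyloxy)-9-hydroxygermacra-1(10),4,11(13)-trien-12,6-olide; 20 (2Z)-2-[(tert-butyldimethylsilyloxy)methyl]but-2-enoic acid
Product: 22 (1(10)Z,2R,4E,6R,7S,9S)-2-(tert-butyldimethylsilyloxy)-9-{(2Z)-2-[(tert-butyldimethylsilyloxy)methyl]but-2-enoyloxy}germacra-1(10),4,11(13)-trien-12,6-olide, via mixed anhydride 21 (not isolated)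
Conditions: 20, 2,4,6-trichlorobenzoyl chloride, Et3N, toluene, rt; then 15, DMAP, toluene, rt
Reagents that add atoms: none
Why: Yamaguchi esterification, in which the C9 hydroxyl attacks the less hindered enoyl carbonyl of the mixed anhydride at room temperature to limit Z to E isomerisation of the angelate-type acid, with retention at C9.

Step 15
Reactants: 22 (1(10)Z,2R,4E,6R,7S,9S)-2-(tert-butyldimethylsilyloxy)-9-{(2Z)-2-[(tert-butyldimethylsilyloxy)methyl]but-2-enoyloxy}germacra-1(10),4,11(13)-trien-12,6-olide
Product: 23 (1(10)Z,2R,4E,6R,7S,9S)-2-hydroxy-9-[(2Z)-2-(hydroxymethyl)but-2-enoyloxy]germacra-1(10),4,11(13)-trien-12,6-olide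
Conditions: HF·pyridine, pyridine, THF, 0 °C to rt
Reagents that add atoms: none
Why: Buffered fluoride cleaves both silyl ethers under non-basic conditions that should leave the α-methylene lactone, the allylic ester and the Z enoate intact.

Compound list
1 | (E)-but-2-enal (crotonaldehyde) | C/C=C/C=O | starting material
2 | allenylboronic acid pinacol ester, 2-(propa-1,2-dien-1-yl)-4,4,5,5-tetramethyl-1,3,2-dioxaborolane | C=C=CB1OC(C)(C)C(C)(C)O1 | starting material
3 | (4R,5E)-hept-5-en-1-yn-4-ol | C#CC[C@@H](O)/C=C/C | intermediate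
4 | tert-butyl[(4R,5E)-hept-5-en-1-yn-4-yloxy]dimethylsilane | C#CC[C@@H](O[Si](C)(C)C(C)(C)C)/C=C/C | intermediate
5 | [(1E,4R,5E)-4-(tert-butyldimethylsilyloxy)-2-methylhepta-1,5-dien-1-yl]dimethylalane (not isolated) | C[Al](C)/C=C(\C)C[C@@H](O[Si](C)(C)C(C)(C)C)/C=C/C | intermediate
6 | tert-butyl{[(1E,4R,5E)-1-iodo-2-methylhepta-1,5-dien-4-yl]oxy}dimethylsilane | I/C=C(\C)C[C@@H](O[Si](C)(C)C(C)(C)C)/C=C/C | intermediate
7 | 2-methylprop-2-enal (methacrolein) | C=C(C)C=O | starting material
8 | (3S)-2-methylhex-1-en-5-yn-3-ol | C=C(C)[C@@H](O)CC#C | intermediate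
9 | triethyl{[(3S)-2-methylhex-1-en-5-yn-3-yl]oxy}silane | C=C(C)[C@@H](O[Si](CC)(CC)CC)CC#C | intermediate
10 | 2-[(1E,4S)-5-methyl-4-(triethylsilyloxy)hexa-1,5-dien-1-yl]-4,4,5,5-tetramethyl-1,3,2-dioxaborolane | C=C(C)[C@@H](O[Si](CC)(CC)CC)C/C=C/B1OC(C)(C)C(C)(C)O1 | intermediate
11 | (3S,5E,7E,10R,11E)-10-(tert-butyldimethylsilyloxy)-2,8-dimethyl-3-(triethylsilyloxy)trideca-1,5,7,11-tetraene | C/C=C/[C@H](O[Si](C)(C)C(C)(C)C)C/C(C)=C/C=C/C[C@H](O[Si](CC)(CC)CC)C(C)=C | intermediate
12 | 2-bromoprop-2-enoic acid (2-bromoacrylic acid) | C=C(Br)C(=O)O | starting material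
13 | (4S,5R)-5-[(1E,4R,5E)-4-(tert-butyldimethylsilyloxy)-2-methylhepta-1,5-dien-1-yl]-3-methylidene-4-[(2S)-3-methyl-2-(triethylsilyloxy)but-3-en-1-yl]oxolan-2-one (trans-lactone) | C=C1C(=O)O[C@H](/C=C(\C)C[C@@H](O[Si](C)(C)C(C)(C)C)/C=C/C)[C@H]1C[C@H](O[Si](CC)(CC)CC)C(C)=C | intermediate
14 | (4S,5R)-5-[(1E,4R,5E)-4-(tert-butyldimethylsilyloxy)-2-methylhepta-1,5-dien-1-yl]-4-[(2S)-2-hydroxy-3-methylbut-3-en-1-yl]-3-methylideneoxolan-2-one | C=C1C(=O)O[C@H](/C=C(\C)C[C@@H](O[Si](C)(C)C(C)(C)C)/C=C/C)[C@H]1C[C@H](O)C(C)=C | intermediate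
15 | (1(10)Z,2R,4E,6R,7S,9S)-2-(tert-butyldimethylsilyloxy)-9-hydroxygermacra-1(10),4,11(13)-trien-12,6-olide | C=C1C(=O)O[C@@H]2/C=C(\C)C[C@@H](O[Si](C)(C)C(C)(C)C)/C=C(/C)[C@@H](O)C[C@@H]12 | intermediate
16 | methyl but-2-ynoate | CC#CC(=O)OC | starting material
17 | methyl 2-(diisobutylalumanyl)but-2-enoate, aluminium cis to H-3 and methyl cis to the ester (not isolated) | C/C=C(/[Al](CC(C)C)CC(C)C)C(=O)OC | intermediate
18 | methyl (2Z)-2-(hydroxymethyl)but-2-enoate (methyl sarracinate) | C/C=C(/CO)C(=O)OC | intermediate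
19 | methyl (2Z)-2-[(tert-butyldimethylsilyloxy)methyl]but-2-enoate | C/C=C(/CO[Si](C)(C)C(C)(C)C)C(=O)OC | intermediate
20 | (2Z)-2-[(tert-butyldimethylsilyloxy)methyl]but-2-enoic acid | C/C=C(/CO[Si](C)(C)C(C)(C)C)C(=O)O | intermediate
21 | mixed anhydride of acid 20 with 2,4,6-trichlorobenzoic acid (not isolated) | C/C=C(/CO[Si](C)(C)C(C)(C)C)C(=O)OC(=O)c1c(Cl)cc(Cl)cc1Cl | intermediate
22 | (1(10)Z,2R,4E,6R,7S,9S)-2-(tert-butyldimethylsilyloxy)-9-{(2Z)-2-[(tert-butyldimethylsilyloxy)methyl]but-2-enoyloxy}germacra-1(10),4,11(13)-trien-12,6-olide | C=C1C(=O)O[C@@H]2/C=C(\C)C[C@@H](O[Si](C)(C)C(C)(C)C)/C=C(/C)[C@@H](OC(=O)/C(=C\C)CO[Si](C)(C)C(C)(C)C)C[C@@H]12 | intermediate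
23 | (1(10)Z,2R,4E,6R,7S,9S)-2-hydroxy-9-[(2Z)-2-(hydroxymethyl)but-2-enoyloxy]germacra-1(10),4,11(13)-trien-12,6-olide (CNP0273961.1) | C=C1C(=O)O[C@@H]2/C=C(\C)C[C@@H](O)/C=C(/C)[C@@H](OC(=O)/C(=C\C)CO)C[C@@H]12 | target

Total step count: 15. Longest linear sequence: 9 steps (steps 1, 2, 3, 7, 8, 9, 10, 14, 15).

Steps most likely to fail

Step 8. What may go wrong: face selection in the carbopalladation rests on the ligand alone, so both trans-lactones (epimeric at C6 and C7) may form. The cis-lactone may persist if re-ionisation is slow. The alkenylpalladium may also add to bromoacrylate or to the product. Fallback, setting out from 6 and 9 and coming back at 13: the lactone is built instead by a catalytic asymmetric chromium-mediated 2-(alkoxycarbonyl)allylation of Nozaki–Hiyama–Kishi type followed by lactonisation, which makes the C6–C7 bond. Iodide 6 is lithiated (t-BuLi, Et2O, −78 °C) and formylated with DMF to give (2E,5R,6E)-5-(tert-butyldimethylsilyloxy)-3-methylocta-2,6-dienal F1. Alkyne 9 is deprotonated (n-BuLi, THF, −78 °C) and trapped with methyl chloroformate to give methyl (5S)-6-methyl-5-(triethylsilyloxy)hept-6-en-2-ynoate F2. Hydroalumination (i-Bu2AlH, N-methylmorpholine N-oxide, THF) and trapping with formaldehyde give methyl (2Z,5S)-2-(hydroxymethyl)-6-methyl-5-(triethylsilyloxy)hepta-2,6-dienoate F3. An Appel reaction (CBr4, PPh3, CH2Cl2, 0 °C) gives methyl (2E,5S)-2-(bromomethyl)-6-methyl-5-(triethylsilyloxy)hepta-2,6-dienoate F4. F4 and F1 are then coupled with CrCl2 (10 mol %), a chiral sulfonamide–oxazoline ligand, manganese powder and Cp2ZrCl2 in THF at room temperature. The anti-selective addition of the allylchromium species, with the aldehyde face chosen by the ligand, should give after spontaneous lactonisation the trans-lactone 13.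

Step 10. What may go wrong: oligomerisation instead of ring closure, because both alkenes are hindered and the ten-membered ring is strained; a mixture of alkene isomers at C1=C10 is a second uncertainty. Fallback, setting out from 14 and coming back at 15: the ring is closed without the silyl ether, and the hydroxyl groups are told apart afterwards. The silyl ether of 14 is cleaved (HF·pyridine, THF, 0 °C) to give (4S,5R)-4-[(2S)-2-hydroxy-3-methylbut-3-en-1-yl]-5-[(1E,4R,5E)-4-hydroxy-2-methylhepta-1,5-dien-1-yl]-3-methylideneoxolan-2-one F5. Metathesis of this bis-allylic diol (second-generation Hoveyda–Grubbs catalyst, toluene, 1 mM, 90 °C), where both hydroxyl groups can assist the catalyst and the bulky group at C2 is absent, should give (1(10)Z,2R,4E,6R,7S,9S)-2,9-dihydroxygermacra-1(10),4,11(13)-trien-12,6-olide F6. Site-selective silylation (TBSCl, imidazole, CH2Cl2, −20 °C) of the less hindered C2 hydroxyl (the C9 hydroxyl is flanked by the methyl-bearing C10) returns 15.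

Step 14. What may go wrong: slow acylation of the hindered ring alcohol, which gives time for Z to E isomerisation of the activated acid and for migration of the lactone to O9 under the basic conditions. Fallback, setting out from 14 and 20 and coming back at 22: the order of ring closure and acylation is inverted. The less hindered acyclic alcohol 14 is esterified with 20 by the same mixed-anhydride method (via 21) to give the C9 (2Z)-2-[(tert-butyldimethylsilyloxy)methyl]but-2-enoate of 14 F7. Ring-closing metathesis of F7 (second-generation Hoveyda–Grubbs catalyst, toluene, 1 mM, 90 °C) then gives 22 directly.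

Further compounds
F1 | step 8 | (2E,5R,6E)-5-(tert-butyldimethylsilyloxy)-3-methylocta-2,6-dienal | O=C/C=C(\C)C[C@@H](O[Si](C)(C)C(C)(C)C)/C=C/C
F2 | step 8 | methyl (5S)-6-methyl-5-(triethylsilyloxy)hept-6-en-2-ynoate | COC(=O)C#CC[C@H](O[Si](CC)(CC)CC)C(C)=C
F3 | step 8 | methyl (2Z,5S)-2-(hydroxymethyl)-6-methyl-5-(triethylsilyloxy)hepta-2,6-dienoate | COC(=O)/C(CO)=C\C[C@H](O[Si](CC)(CC)CC)C(C)=C
F4 | step 8 | methyl (2E,5S)-2-(bromomethyl)-6-methyl-5-(triethylsilyloxy)hepta-2,6-dienoate | COC(=O)/C(CBr)=C\C[C@H](O[Si](CC)(CC)CC)C(C)=C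
F5 | step 10 | (4S,5R)-4-[(2S)-2-hydroxy-3-methylbut-3-en-1-yl]-5-[(1E,4R,5E)-4-hydroxy-2-methylhepta-1,5-dien-1-yl]-3-methylideneoxolan-2-one | C=C1C(=O)O[C@H](/C=C(\C)C[C@@H](O)/C=C/C)[C@H]1C[C@H](O)C(C)=C
F6 | step 10 | (1(10)Z,2R,4E,6R,7S,9S)-2,9-dihydroxygermacra-1(10),4,11(13)-trien-12,6-olide | C=C1C(=O)O[C@@H]2/C=C(\C)C[C@@H](O)/C=C(/C)[C@@H](O)C[C@@H]12
F7 | step 14 | C9 (2Z)-2-[(tert-butyldimethylsilyloxy)methyl]but-2-enoate of acyclic alcohol 14 | C=C1C(=O)O[C@H](/C=C(\C)C[C@@H](O[Si](C)(C)C(C)(C)C)/C=C/C)[C@H]1C[C@H](OC(=O)/C(=C\C)CO[Si](C)(C)C(C)(C)C)C(C)=C
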